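**Retrosynthetic overview**
1. Target (exo,exo-2,6-diaryl-3,7-dioxabicyclo[3.3.0]octane; aryl-bearing carbons R, ring-fusion carbons S) ⇒ Pd-deallylation of allyl ether **17** ⇒ double 5-exo-tet O-alkylation of bis-tosylate **16** ⇒ tetraol **14** ⇒ LiAlH4 reduction of cis-fused bis-lactone **13**.
2. **13** ⇒ lactonisation of hydroxy-lactone **12** ⇒ ketoreductase dynamic reductive resolution of α-aroyl lactone **11**, which sets the second ring's centres (C3a/C4).
3. **11** ⇒ aldol/oxidation of trans-paraconate **8** ⇒ Ru-catalysed asymmetric transfer hydrogenation with dynamic kinetic resolution of 2-aroylsuccinate **7**, which sets C1/C6a.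
4. Rings form in this order: lactone A (Step 4), lactone B (Step 8), then both THF rings together (Step 11).

Assumption: the free 4-OH of the syringyl ring is carried as an allyl ether and removed in the last step. The 3,4,5-trimethoxyphenyl ring needs no protection.

---

**Step 1**
Reactants: 1 acetosyringone; 2 allyl bromide
Product: 3 1-[4-(allyloxy)-3,5-dimethoxyphenyl]ethan-1-one
Conditions: K2CO3, acetone, reflux
Reagents that add atoms: allyl bromide, C=CCBr
Why: Williamson O-allylation masks the phenol with a group that survives base, hydride, Ru–H and Lewis-acid steps and is removed under neutral Pd(0) conditions. No stereocentre is formed.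

**Step 2**
Reactants: 3; 4 dimethyl carbonate
Product: 5 methyl 3-[4-(allyloxy)-3,5-dimethoxyphenyl]-3-oxopropanoate
Conditions: NaH, (MeO)2CO, THF, reflux (cat. MeOH)
Reagents that add atoms: dimethyl carbonate, COC(=O)OC
Why: Crossed Claisen (methoxycarbonylation) is driven by the acidic β-keto-ester enolate. No stereocentre is formed.

**Step 3**
Reactants: 5; 6 methyl bromoacetate
Product: 7 dimethyl 2-[4-(allyloxy)-3,5-dimethoxybenzoyl]butanedioate (2-aroylsuccinate)
Conditions: NaH (1.05 equiv), THF/DMF, 0 °C → rt
Reagents that add atoms: methyl bromoacetate, COC(=O)CBr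
Why: C-Alkylation of the stabilised enolate. The only stereogenic carbon in 7 is the acidic α-CH (pKa ≈ 11), which epimerises freely, so 7 is an undefined, rapidly equilibrating substrate.

**Step 4**
Reactants: 7
Product: 8 methyl (2R,3R)-2-[4-(allyloxy)-3,5-dimethoxyphenyl]-5-oxooxolane-3-carboxylate (trans-paraconate)
Conditions: (R,R)-RuCl(p-cymene)(TsDPEN) (1 mol %), HCO2H/Et3N 5:2, EtOAc, 35 °C, 24 h; then PPTS (10 mol %), PhMe, 50 °C
Reagents that add atoms: none
Why: Noyori–Ikariya asymmetric transfer hydrogenation with dynamic kinetic resolution: the labile α-centre of 7 equilibrates, the (R,R)-Ru–H delivers hydride to the aroyl face giving the (R)-benzylic carbinol with syn selectivity, and the syn hydroxy-diester lactonises onto the CH2CO2Me arm to the 2,3-trans lactone. This sets Ca and Cd (target C1/C6a).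

**Step 5**
Reactants: 8; 9 3,4,5-trimethoxybenzaldehyde
Product: 10 methyl (2R,3R)-2-[4-(allyloxy)-3,5-dimethoxyphenyl]-4-[hydroxy(3,4,5-trimethoxyphenyl)methyl]-5-oxooxolane-3-carboxylate (mixture of diastereomers at C4 and the carbinol)
Conditions: LiHMDS (1.05 equiv), THF, −78 °C; then 9, −78 °C, 1 h; NH4Cl
Reagents that add atoms: 3,4,5-trimethoxybenzaldehyde, COc1cc(C=O)cc(OC)c1OC
Why: Aldol addition of the kinetically formed lactone α-enolate, which is more acidic and less hindered than the ester α-CH. The two new centres are left undefined on purpose because both are erased in Step 6.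

**Step 6**
Reactants: 10
Product: 11 methyl (2R,3R)-2-[4-(allyloxy)-3,5-dimethoxyphenyl]-5-oxo-4-(3,4,5-trimethoxybenzoyl)oxolane-3-carboxylate (C4 epimerisable, keto/enol)
Conditions: Dess–Martin periodinane, NaHCO3, CH2Cl2, rt
Reagents that add atoms: none
Why: Oxidation of the secondary benzylic alcohol converges all diastereomers into one α-aroyl lactone, a β-keto-lactone whose C4 epimerises readily, which is the substrate type needed for a dynamic resolution.

**Step 7**
Reactants: 11
Product: 12 methyl (2R,3R,4R)-2-[4-(allyloxy)-3,5-dimethoxyphenyl]-4-[(R)-hydroxy(3,4,5-trimethoxyphenyl)methyl]-5-oxooxolane-3-carboxylate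
Conditions: KRED (screened ketoreductase), NADP+ (0.5 mol %), GDH, glucose, 100 mM KPi pH 7.0, 15 % DMSO, 30 °C, 24 h
Reagents that add atoms: none
Why: Ketoreductase (oxidoreductase) dynamic reductive kinetic resolution: the enzyme reduces one aroyl face while C4 epimerises. It selects the (R)-carbinol and the syn, cis-to-CO2Me epimer, setting Cc and Cf (target C3a/C4) with the aryl exo; a panel enzyme with this selectivity is assumed.

**Step 8**
Reactants: 12
Product: 13 (3R,3aR,6R,6aR)-3-[4-(allyloxy)-3,5-dimethoxyphenyl]-6-(3,4,5-trimethoxyphenyl)tetrahydro-1H,3H-furo[3,4-c]furan-1,4-dione (cis-fused bis-lactone)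
Conditions: CSA (10 mol %), PhMe, 4 Å MS, 50 °C
Reagents that add atoms: none
Why: Acid-catalysed intramolecular transesterification (5-exo lactonisation) of the carbinol onto the methyl ester, possible only for the cis epimer, so it locks the cis ring fusion and lets any trans diastereomer be removed. No stereocentre is changed.

**Step 9**
Reactants: 13
Product: 14 (1R,2S,3S,4R)-1-[4-(allyloxy)-3,5-dimethoxyphenyl]-2,3-bis(hydroxymethyl)-4-(3,4,5-trimethoxyphenyl)butane-1,4-diol
Conditions: LiAlH4 (4 equiv), THF, 0 °C → rt; Rochelle salt work-up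
Reagents that add atoms: none
Why: Hydride reduction of both lactones to primary and secondary alcohols; all four stereocentres lie away from the reacting carbonyls and are untouched.

**Step 10**
Reactants: 14; 15 p-toluenesulfonyl chloride
Product: 16 bis(primary tosylate) of 14
Conditions: TsCl (2.3 equiv), pyridine, CH2Cl2, 0 °C → rt, 16 h
Reagents that add atoms: TsCl, Cc1ccc(S(=O)(=O)Cl)cc1
Why: Sulfonylation is selective for the unhindered primary hydroxyls over the secondary benzylic ones; leaving no free primary OH prevents cyclodehydration between the two primary alcohols.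

**Step 11**
Reactants: 16
Product: 17 (1R,3aS,4R,6aS)-1-[4-(allyloxy)-3,5-dimethoxyphenyl]-4-(3,4,5-trimethoxyphenyl)tetrahydro-1H,3H-furo[3,4-c]furan
Conditions: NaH (3 equiv), THF (0.01 M), 0 °C → 50 °C
Reagents that add atoms: none
Why: Double intramolecular Williamson etherification: each benzylic alkoxide can close a 5-membered ring only on its matching primary tosylate. SN2 occurs at CH2, so all four stereocentres are retained.

**Step 12**
Reactants: 17
Product: 18 target, (1R,3aS,4R,6aS)-1-(4-hydroxy-3,5-dimethoxyphenyl)-4-(3,4,5-trimethoxyphenyl)tetrahydro-1H,3H-furo[3,4-c]furan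
Conditions: Pd(PPh3)4 (5 mol %), K2CO3, MeOH, rt, 3 h
Reagents that add atoms: none
Why: Pd(0)-catalysed Tsuji–Trost deallylation under neutral-to-mild basic conditions leaves the benzylic ether C–O bonds and all stereocentres intact.

---

**Compound list**

| No. | Name | SMILES | Role |
|---|---|---|---|
| 1 | acetosyringone | CC(=O)c1cc(OC)c(O)c(OC)c1 | starting material |
| 2 | allyl bromide | C=CCBr | starting material |
| 3 | 1-[4-(allyloxy)-3,5-dimethoxyphenyl]ethanone | CC(=O)c1cc(OC)c(OCC=C)c(OC)c1 | intermediate |
| 4 | dimethyl carbonate | COC(=O)OC | starting material |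
| 5 | methyl 3-aryl-3-oxopropanoate | COC(=O)CC(=O)c1cc(OC)c(OCC=C)c(OC)c1 | intermediate |
| 6 | methyl bromoacetate | COC(=O)CBr | starting material |
| 7 | dimethyl 2-aroylsuccinate (labile α-centre) | COC(=O)CC(C(=O)OC)C(=O)c1cc(OC)c(OCC=C)c(OC)c1 | intermediate |
| 8 | methyl (2R,3R)-trans-paraconate | COc1cc([C@@H]2OC(=O)C[C@H]2C(=O)OC)cc(OC)c1OCC=C | intermediate |
| 9 | 3,4,5-trimethoxybenzaldehyde | COc1cc(C=O)cc(OC)c1OC | starting material |
| 10 | aldol adduct (C4/carbinol undefined) | COc1cc([C@@H]2OC(=O)C(C(O)c3cc(OC)c(OC)c(OC)c3)[C@H]2C(=O)OC)cc(OC)c1OCC=C | intermediate |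
| 11 | α-aroyl lactone (C4 epimerisable) | COc1cc([C@@H]2OC(=O)C(C(=O)c3cc(OC)c(OC)c(OC)c3)[C@H]2C(=O)OC)cc(OC)c1OCC=C | intermediate |
| 12 | hydroxy-lactone (2R,3R,4R; carbinol R) | COc1cc([C@@H]2OC(=O)[C@@H]([C@@H](O)c3cc(OC)c(OC)c(OC)c3)[C@H]2C(=O)OC)cc(OC)c1OCC=C | intermediate |
| 13 | cis-fused bis-lactone (all R) | COc1cc([C@@H]2OC(=O)[C@@H]3[C@H]2C(=O)O[C@H]3c2cc(OC)c(OC)c(OC)c2)cc(OC)c1OCC=C | intermediate |
| 14 | tetraol (1R,2S,3S,4R) | COc1cc([C@H](O)[C@H](CO)[C@@H](CO)[C@@H](O)c2cc(OC)c(OC)c(OC)c2)cc(OC)c1OCC=C | intermediate |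
| 15 | p-toluenesulfonyl chloride | Cc1ccc(S(=O)(=O)Cl)cc1 | starting material |
| 16 | bis-tosylate | COc1cc([C@H](O)[C@H](COS(=O)(=O)c2ccc(C)cc2)[C@@H](COS(=O)(=O)c2ccc(C)cc2)[C@@H](O)c2cc(OC)c(OC)c(OC)c2)cc(OC)c1OCC=C | intermediate |
| 17 | allyl-protected furofuran | COc1cc([C@@H]2OC[C@@H]3[C@H]2CO[C@H]3c2cc(OC)c(OC)c(OC)c2)cc(OC)c1OCC=C | intermediate |
| 18 | target | COc1cc([C@@H]2OC[C@@H]3[C@H]2CO[C@H]3c2cc(OC)c(OC)c(OC)c2)cc(OC)c1O | target |

**Total steps:** 12. **Longest linear sequence:** 12 (1 → 18).

**Three steps most likely to fail**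
1. **Step 7 (ketoreductase dynamic resolution).** The enzyme may not give the syn, cis, exo-aryl diastereomer with high selectivity on this bulky substrate.
   - Fallback: drop catalyst control and use a thermodynamic aldol–lactonisation. Treat 8 with LDA and 9, then DBU in toluene at 60 °C so that retro-aldol and epimerisation funnel the cis-aldolates into bis-lactone 13 through irreversible lactonisation. Separate the exo,exo isomer by chromatography.
2. **Step 4 (Ru-catalysed transfer hydrogenation with dynamic kinetic resolution).** Syn:anti ratio or ee may be modest for the 2-aroylsuccinate.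
   - Fallback: set Ca by Ru-catalysed transfer hydrogenation of the α-unsubstituted β-keto ester 5. Then do a Fräter–Seebach dianion alkylation with methyl bromoacetate, lactonise to the cis-paraconate, and epimerise C3 with DBU to trans-8.
3. **Step 11 (double Williamson closure).** Competing Grob fragmentation of the 1,3-alkoxide/tosylate pairs, or oligomerisation, could lower the yield.
   - Fallback: convert 13 to its bis-lactol with DIBAL (−78 °C), then deoxygenate with Et3SiH/BF3·OEt2 at −78 °C to give 17. This replaces SN2 ring closure with oxocarbenium reduction.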